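Assumption: the target SMILES has no stereocentre, stereogenic axis or stereogenic double bond (achiral, two identical halves). "Single enantiomer" therefore needs no stereocontrol, and no SMILES below carries a stereo descriptor.

**Retrosynthetic overview**
- Cut the central CH2–O–CH2 ether first. The target is the dehydrative dimer of two molecules of lanosol (2,3-dibromo-4,5-dihydroxybenzyl alcohol), joined through its p-quinone methide.
- Lanosol comes from 2,3-dibromo-4,5-dihydroxybenzaldehyde by C=O reduction.
- The dibromoaldehyde comes from protocatechualdehyde by two successive aromatic brominations, first ortho to the 4-OH and then para to the 3-OH.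
- No ring is formed, because both benzene rings are bought. The route uses no protecting groups and sets no stereocentre.

**Route**

Step 1
Reactants: 1 3,4-dihydroxybenzaldehyde (protocatechualdehyde)
Product: 3 2,3-dibromo-4,5-dihydroxybenzaldehyde, via 3-bromo-4,5-dihydroxybenzaldehyde 2 (not isolated)
Conditions: Br2 (2.2 equiv), AcOH, rt then 50 °C; pour into ice water, filter
Reagents that add atoms: bromine, BrBr
Why: In this double electrophilic aromatic bromination the first Br enters ortho to the 4-OH and meta to CHO (as with vanillin), the second enters para to the 3-OH at the carbon next to the first Br, and the electron-poor catechol resists oxidation in acidic AcOH; no stereocentre is formed.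

Step 2
Reactants: 3 2,3-dibromo-4,5-dihydroxybenzaldehyde
Product: 4 2,3-dibromo-4,5-dihydroxybenzyl alcohol (lanosol)
Conditions: NaBH4 (1.5 equiv), THF–H2O 4:1, N2, 0 °C to rt; 1 M HCl to pH 4–5 at 0 °C, EtOAc extraction
Reagents that add atoms: none
Why: Borohydride 1,2-reduction of the aldehyde (as in vanillin to vanillyl alcohol) leaves the aryl bromides and phenols untouched, and the alcohol-free solvent with a cold, mild quench keeps the solvolysis-prone benzylic alcohol from forming alkyl ethers; no stereocentre is formed.

Step 3
Reactants: 4 2,3-dibromo-4,5-dihydroxybenzyl alcohol (two molecules; one ionises, the other is the nucleophile)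
Product: 6 bis(2,3-dibromo-4,5-dihydroxybenzyl) ether, via 2,3-dibromo-6-hydroxy-4-methylidenecyclohexa-2,5-dien-1-one 5 (not isolated)
Conditions: Amberlyst-15 (H+ form, cat.), 4 Å MS, 1,4-dioxane (1 M), 70 °C, Ar; filter off resin and sieves, concentrate, crystallise or chromatograph
Reagents that add atoms: none
Why: In this acid-catalysed dehydrative homo-etherification through a p-quinone methide (the SN1-type solvolysis that turns lanosol into its methyl or ethyl ether in alcohols), the 4-OH para to CH2OH lets 4 lose water to 5 (reacting as its O-protonated form), the primary OH of a second 4 is the best nucleophile present, all O-adducts are reversible and funnel to the dialkyl ether as the sieves take up water, and the twice-brominated ring with one hindered free CH is a poor Friedel–Crafts partner; no stereocentre is formed.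

**Compound list**
1 | 3,4-dihydroxybenzaldehyde (protocatechualdehyde) | O=Cc1ccc(O)c(O)c1 | starting material
2 | 3-bromo-4,5-dihydroxybenzaldehyde | O=Cc1cc(O)c(O)c(Br)c1 | intermediate (not isolated)
3 | 2,3-dibromo-4,5-dihydroxybenzaldehyde | O=Cc1cc(O)c(O)c(Br)c1Br | intermediate
4 | 2,3-dibromo-4,5-dihydroxybenzyl alcohol (lanosol) | OCc1cc(O)c(O)c(Br)c1Br | intermediate
5 | 2,3-dibromo-6-hydroxy-4-methylidenecyclohexa-2,5-dien-1-one (p-quinone methide of 4) | C=C1C=C(O)C(=O)C(Br)=C1Br | intermediate (not isolated)
6 | bis(2,3-dibromo-4,5-dihydroxybenzyl) ether | Oc1cc(COCc2cc(O)c(O)c(Br)c2Br)c(Br)c(Br)c1O | target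

**Step count**
- Total step count: 3
- Longest linear sequence: 3 (linear route; 4 is used twice in step 3)

**Steps most likely to fail, most risky first**

Step 3. The risks are incomplete conversion of an equilibrium reaction, C-benzylation at the free ring CH, and ipso attack with loss of formaldehyde to give diarylmethanes. The fallback sets out from 3 and comes back at 6, and it never generates a benzylic cation on a free phenol.
- Acetylation of 3 (Ac2O, pyridine, cat. DMAP, CH2Cl2, 0 °C) gives 4,5-diacetoxy-2,3-dibromobenzaldehyde F1.
- Et3SiH (1.2 equiv) and TMSOTf (10 mol %) in CH2Cl2 at 0 °C first hydrosilylate F1 to 4,5-diacetoxy-2,3-dibromobenzyl triethylsilyl ether F2, which is not isolated.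
- F2 condenses with a second F1 to an oxocarbenium ion, and the silane reduces this to bis(4,5-diacetoxy-2,3-dibromobenzyl) ether F3. This is a reductive homo-etherification, and the acetoxy-deactivated ring allows neither over-reduction nor Friedel–Crafts chemistry.
- N2H4·H2O (4.5 equiv) in THF at 0 °C under Ar removes the four aryl acetates under nearly neutral, reducing conditions and delivers 6.

Step 1. The risks are oxidation of the catechol to the o-quinone by Br2, a stall at the monobromide, and bromodeformylation or over-bromination. The fallback sets out from 2 and comes back at 3.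
- The bromination of 1 is stopped after 1.0 equiv Br2 at rt and 2 is isolated (it is also sold).
- MeI, K2CO3, DMF, rt caps the oxidisable catechol as 3-bromo-4,5-dimethoxybenzaldehyde F4.
- Br2, cat. Fe powder, AcOH, 60 °C places the second Br para to the 5-OMe and gives 2,3-dibromo-4,5-dimethoxybenzaldehyde F5. The flanked 4-OMe has no free ortho or para site, so it does not compete as a director.
- BBr3 (3 equiv), CH2Cl2, −78 °C to rt, then water, cleaves both methyl ethers to 3.

Step 2. The risks are catechol–borate chelates and water solubility that hamper isolation, a phenoxide that deactivates the aldehyde, and an acidic quench that starts solvolysis of 4. The fallback sets out from 3 and comes back at 4.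
- TBSCl (2.5 equiv), imidazole, DMF, rt gives 2,3-dibromo-4,5-bis(tert-butyldimethylsilyloxy)benzaldehyde F6.
- DIBAL-H, CH2Cl2, −78 °C reduces this neutral, lipophilic aldehyde to [2,3-dibromo-4,5-bis(tert-butyldimethylsilyloxy)phenyl]methanol F7, which is purified by ordinary chromatography.
- Et3N·3HF, THF, 0 °C removes both silyl groups without acid or alcohol and gives 4.

**Further compounds**
F1 | step 3 | 4,5-diacetoxy-2,3-dibromobenzaldehyde | CC(=O)Oc1cc(C=O)c(Br)c(Br)c1OC(C)=O
F2 | step 3 | 4,5-diacetoxy-2,3-dibromobenzyl triethylsilyl ether | CC[Si](CC)(CC)OCc1cc(OC(C)=O)c(OC(C)=O)c(Br)c1Br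
F3 | step 3 | bis(4,5-diacetoxy-2,3-dibromobenzyl) ether | CC(=O)Oc1cc(COCc2cc(OC(C)=O)c(OC(C)=O)c(Br)c2Br)c(Br)c(Br)c1OC(C)=O
F4 | step 1 | 3-bromo-4,5-dimethoxybenzaldehyde | COc1cc(C=O)cc(Br)c1OC
F5 | step 1 | 2,3-dibromo-4,5-dimethoxybenzaldehyde | COc1cc(C=O)c(Br)c(Br)c1OC
F6 | step 2 | 2,3-dibromo-4,5-bis(tert-butyldimethylsilyloxy)benzaldehyde | O=Cc1cc(O[Si](C)(C)C(C)(C)C)c(O[Si](C)(C)C(C)(C)C)c(Br)c1Br
F7 | step 2 | [2,3-dibromo-4,5-bis(tert-butyldimethylsilyloxy)phenyl]methanol | OCc1cc(O[Si](C)(C)C(C)(C)C)c(O[Si](C)(C)C(C)(C)C)c(Br)c1Br
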